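**Retrosynthetic overview**

- Last bond: O1–C2 of the dihydropyranone, closed by a catalyst-controlled 6-endo oxa-Michael addition of a 1,3-diketone enol onto its own crotonyl unit. This sets the R centre.
- The enol–enone coumarin comes from a Knoevenagel/translactonisation cascade (coumarin lactone C–O) between a salicylaldehyde lactol and 4-hydroxy-6-propenyl-2-pyrone.
- The lactol comes from 2,4-dimethylresorcinol by formylation, MOM protection, and aldehyde-directed ortho-lithiation with opening of (S)-propylene oxide (S centre from the chiral pool).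
- The pyrone comes from C-acylation of the diketene–acetone adduct with crotonyl chloride, then acylketene cyclisation.
- Ring order: benzene ring bought, then the coumarin pyranone ring (step 6), then the dihydropyranone ring (step 7).

Assumption: 2,4-dimethylresorcinol, (S)-propylene oxide, 2,2,6-trimethyl-4H-1,3-dioxin-4-one and (E)-crotonyl chloride are taken as catalogue items.

**Route**

Step 1
Reactants: 1 2,4-dimethylresorcinol (2,4-dimethylbenzene-1,3-diol)
Product: 3 2,4-dihydroxy-3,5-dimethylbenzaldehyde, via aryl iminium chloride 2 (not isolated)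
Conditions: POCl3, DMF, 0 °C → rt; then H2O, 60 °C
Reagents that add atoms: DMF, CN(C)C=O; water, O
Why: Vilsmeier–Haack formylation, in which the chloroiminium ion attacks the only free ring position that is ortho/para to the two hydroxyls (the other free position is meta to both) and water then hydrolyses iminium salt 2 to the aldehyde.

Step 2
Reactants: 3 2,4-dihydroxy-3,5-dimethylbenzaldehyde
Product: 5 2,4-bis(methoxymethoxy)-3,5-dimethylbenzaldehyde, via disodium bis-phenoxide 4 (not isolated)
Conditions: NaH, MOMCl, DMF, 0 °C → rt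
Reagents that add atoms: chloromethyl methyl ether (MOMCl), COCCl
Why: Williamson-type O-alkylation, in which NaH deprotonates both phenols (the chelated ortho one included) and the small, reactive chloromethyl ether alkylates both oxygens of 4.

Step 3
Reactants: 5 2,4-bis(methoxymethoxy)-3,5-dimethylbenzaldehyde; 6 (S)-propylene oxide [(2S)-2-methyloxirane]
Product: 10 (3S)-6,8-dihydroxy-3,5,7-trimethyl-3,4-dihydro-1H-isochromen-1-ol, via lithium α-amino alkoxide 7 (not isolated), via ring-lithiated α-amino alkoxide 8 (not isolated), via bis-MOM lactol 9 (not isolated)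
Conditions: LiN(Me)CH2CH2NMe2 (from the amine and n-BuLi), THF, −20 °C; n-BuLi, −20 → 0 °C; 6, BF3·OEt2, −78 °C; then 3 M HCl, THF, 40 °C
Reagents that add atoms: none
Why: Comins-type in situ aldehyde protection and directed ortho-metalation, in which the lithium amide adds to the aldehyde (7), its chelating diamine arm directs n-BuLi to the only ring hydrogen (8), BF3-assisted SN2 opening of the epoxide at its CH2 terminus leaves the stereocentre of 6 untouched (S stays S), and aqueous HCl releases the aldehyde, which closes to lactol 9, and cleaves both MOM acetals.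

Step 4
Reactants: 11 2,2,6-trimethyl-4H-1,3-dioxin-4-one; 12 (E)-crotonyl chloride [(2E)-but-2-enoyl chloride]
Product: 14 2,2-dimethyl-6-[(3E)-2-oxopent-3-en-1-yl]-4H-1,3-dioxin-4-one, via lithium dienolate 13 (not isolated)
Conditions: LiN(SiMe3)2 (2 equiv, with 2 equiv of 11), THF, −78 °C; then 12 (1 equiv), −78 °C
Reagents that add atoms: none
Why: vinylogous Claisen-type C-acylation, in which the γ-carbon of dienolate 13 attacks the acid chloride 1,2-selectively at low temperature and the second equivalent of enolate serves as base for the more acidic product, as established for cinnamoyl chlorides.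

Step 5
Reactants: 14 2,2-dimethyl-6-[(3E)-2-oxopent-3-en-1-yl]-4H-1,3-dioxin-4-one
Product: 16 4-hydroxy-6-[(1E)-prop-1-en-1-yl]-2H-pyran-2-one, via acylketene 15 (not isolated)
Conditions: PhMe, 110 °C
Reagents that add atoms: none
Why: thermal retro-hetero-Diels–Alder loss of acetone gives acylketene 15, which is trapped intramolecularly by the enol oxygen of the side-chain ketone to close the 4-hydroxy-2-pyrone.

Step 6
Reactants: 10 (3S)-6,8-dihydroxy-3,5,7-trimethyl-3,4-dihydro-1H-isochromen-1-ol; 16 4-hydroxy-6-[(1E)-prop-1-en-1-yl]-2H-pyran-2-one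
Product: 18 7-hydroxy-5-[(2S)-2-hydroxypropyl]-6,8-dimethyl-3-[(4E)-3-oxohex-4-enoyl]-2H-chromen-2-one, via Knoevenagel adduct 17 (not isolated)
Conditions: piperidine (10 mol%), AcOH (10 mol%), EtOH, 50 °C
Reagents that add atoms: none
Why: Knoevenagel condensation/translactonisation cascade known for salicylaldehydes and 4-hydroxy-6-methyl-2-pyrone, in which the open hydroxy-aldehyde form of 10 condenses at C3 of the pyrone (17), the ortho-phenol then attacks the pyrone lactone carbonyl to close the coumarin lactone and release the 1,3-diketone, and the diketonate present under the amine buffer is too poor an oxa-Michael partner to consume the enone.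

Step 7
Reactants: 18 7-hydroxy-5-[(2S)-2-hydroxypropyl]-6,8-dimethyl-3-[(4E)-3-oxohex-4-enoyl]-2H-chromen-2-one
Product: 19 7-hydroxy-5-[(2S)-2-hydroxypropyl]-6,8-dimethyl-3-[(2R)-2-methyl-4-oxo-3,4-dihydro-2H-pyran-6-yl]-2H-chromen-2-one
Conditions: 3,3′-bis(2,4,6-triisopropylphenyl)-1,1′-binaphthalene-2,2′-diyl N-triflylphosphoramide (10 mol%, enantiomer chosen for the 2R dihydropyranone), CHCl3, 4 Å MS, −20 °C
Reagents that add atoms: none
Why: Proposed new method: a confined chiral Brønsted acid catalyses a catalyst-controlled 6-endo-trig oxa-Michael ring closure of an acyclic 1,3-diketone enol onto its own crotonyl unit, the acid protonating or hydrogen-bonding the cross-conjugated dienone carbonyl while its basic P=O/S=O oxygen holds the enol O–H, so that the enol oxygen on the coumarin side adds to one face of the β-carbon inside the chiral ion pair (equally an acid-accelerated oxa-6π closure of the 1-oxatriene tautomer followed by tautomerisation) and the new C–O bond sets C2 of the dihydropyranone as R without touching the remote carbinol; the closest known chemistry is the racemic protic-acid cyclisation of ene-1,3-diones to 2,3-dihydro-4H-pyran-4-ones, chiral phosphoric-acid and amine–thiourea catalysed intramolecular oxa-Michael additions of phenols to enones (chromanones, flavanones), and chiral N-triflylphosphoramide-catalysed Nazarov cyclisation of dienones.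

**Compound list**

1 | 2,4-dimethylresorcinol | Cc1ccc(O)c(C)c1O | starting material
2 | N-[(2,4-dihydroxy-3,5-dimethylphenyl)methylidene]-N-methylmethanaminium chloride | C[N+](C)=Cc1cc(C)c(O)c(C)c1O.[Cl-] | intermediate (not isolated)
3 | 2,4-dihydroxy-3,5-dimethylbenzaldehyde | Cc1cc(C=O)c(O)c(C)c1O | intermediate
4 | disodium 4-formyl-2,6-dimethylbenzene-1,3-diolate | [Na+].[Na+].Cc1cc(C=O)c([O-])c(C)c1[O-] | intermediate (not isolated)
5 | 2,4-bis(methoxymethoxy)-3,5-dimethylbenzaldehyde | Cc1cc(C=O)c(OCOC)c(C)c1OCOC | intermediate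
6 | (S)-propylene oxide | C[C@H]1CO1 | starting material
7 | lithium [2,4-bis(methoxymethoxy)-3,5-dimethylphenyl]{[2-(dimethylamino)ethyl](methyl)amino}methanolate (either configuration at the aminal carbon) | CN(C)CCN(C)C(O[Li])c1cc(C)c(OCOC)c(C)c1OCOC | intermediate (not isolated)
8 | 6-lithio derivative of 7 | CN(C)CCN(C)C(O[Li])c1c([Li])c(C)c(OCOC)c(C)c1OCOC | intermediate (not isolated)
9 | (3S)-6,8-bis(methoxymethoxy)-3,5,7-trimethyl-3,4-dihydro-1H-isochromen-1-ol (C1 epimers) | C[C@H]1Cc2c(C)c(OCOC)c(C)c(OCOC)c2C(O)O1 | intermediate (not isolated)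
10 | (3S)-6,8-dihydroxy-3,5,7-trimethyl-3,4-dihydro-1H-isochromen-1-ol (lactol, C1 epimers; ring-chain tautomer of 2,4-dihydroxy-6-[(2S)-2-hydroxypropyl]-3,5-dimethylbenzaldehyde) | C[C@H]1Cc2c(C)c(O)c(C)c(O)c2C(O)O1 | intermediate
11 | 2,2,6-trimethyl-4H-1,3-dioxin-4-one | CC1=CC(=O)OC(C)(C)O1 | starting material
12 | (E)-crotonyl chloride | C/C=C/C(Cl)=O | starting material
13 | lithium 2,2-dimethyl-6-methylidene-6H-1,3-dioxin-4-olate | C=C1C=C(O[Li])OC(C)(C)O1 | intermediate (not isolated)
14 | 2,2-dimethyl-6-[(3E)-2-oxopent-3-en-1-yl]-4H-1,3-dioxin-4-one | C/C=C/C(=O)CC1=CC(=O)OC(C)(C)O1 | intermediate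
15 | (6E)-octa-1,6-diene-1,3,5-trione (acylketene) | C/C=C/C(=O)CC(=O)C=C=O | intermediate (not isolated)
16 | 4-hydroxy-6-[(1E)-prop-1-en-1-yl]-2H-pyran-2-one | C/C=C/C1=CC(O)=CC(=O)O1 | intermediate
17 | 3-{2,4-dihydroxy-6-[(2S)-2-hydroxypropyl]-3,5-dimethylbenzylidene}-6-[(1E)-prop-1-en-1-yl]-2H-pyran-2,4(3H)-dione | C/C=C/C1=CC(=O)C(=Cc2c(O)c(C)c(O)c(C)c2C[C@H](C)O)C(=O)O1 | intermediate (not isolated)
18 | 7-hydroxy-5-[(2S)-2-hydroxypropyl]-6,8-dimethyl-3-[(4E)-3-oxohex-4-enoyl]-2H-chromen-2-one (drawn as the diketone, present as the chelated enol) | C/C=C/C(=O)CC(=O)c1cc2c(C[C@H](C)O)c(C)c(O)c(C)c2oc1=O | intermediate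
19 | 7-hydroxy-5-[(2S)-2-hydroxypropyl]-6,8-dimethyl-3-[(2R)-2-methyl-4-oxo-3,4-dihydro-2H-pyran-6-yl]-2H-chromen-2-one | Cc1c(O)c(C)c2oc(=O)c(C3=CC(=O)C[C@@H](C)O3)cc2c1C[C@H](C)O | target

**Step count and risks**

Total steps: 7. Longest linear sequence: 5 (steps 1, 2, 3, 6, 7); the pyrone branch is steps 4 and 5.

Three steps most likely to fail:

Step 3. The lithiation site is flanked on both sides, and the excess n-BuLi and the amine donors compete for the epoxide and for BF3. The fallback replaces the α-amino alkoxide by a tertiary amide, a stronger directing group that also changes the oxidation level. It sets out from 1 and comes back at 10.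
- Protect 1 (NaH, MOMCl) to give 1,3-bis(methoxymethoxy)-2,4-dimethylbenzene F1.
- Lithiate next to the acetal oxygen (n-BuLi, TMEDA, 0 °C) and quench with ClCONEt2 to give N,N-diethyl-2,4-bis(methoxymethoxy)-3,5-dimethylbenzamide F2.
- Treat with s-BuLi/TMEDA at −78 °C, then 6 and BF3·OEt2, to give N,N-diethyl-2-[(2S)-2-hydroxypropyl]-4,6-bis(methoxymethoxy)-3,5-dimethylbenzamide F3.
- Heat with 3 M HCl in dioxane at 80 °C, which lactonises and removes both MOM groups, to give (3S)-6,8-dihydroxy-3,5,7-trimethyl-3,4-dihydro-1H-isochromen-1-one F4.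
- Reduce with i-Bu2AlH (4 equiv, CH2Cl2, −78 °C) to lactol 10.

Step 6. The aldehyde is masked as a lactol, is electron-rich and is doubly ortho-substituted. The adduct may also stall before translactonisation, or the enone may suffer amine addition. The fallback changes the carbon nucleophile from the cyclic pyrone to an open-chain β-keto ester, so that the coumarin closes by direct lactonisation instead of translactonisation. It sets out from 14 (with 10) and comes back at 18.
- Heat 14 in toluene with methanol (5 equiv) at 110 °C, so that the acylketene is trapped intermolecularly, to give methyl (6E)-3,5-dioxooct-6-enoate F5.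
- Condense F5 with 10 (piperidine/AcOH, EtOH, 50 °C). Only condensation at C2 (the ester-flanked methylene) can end in irreversible lactonisation with loss of methanol, which gives 18.

Step 7 (the new step). The face selectivity and turnover of the chiral acid are unproven, and a racemic background closure on acidic surfaces would erode the diastereomer ratio. The sense of induction has to be read from the first run; both enantiomers of the acid are equally available. The fallback uses known chemistry and takes the R centre from the chiral pool. It sets out from 10 and comes back at 19.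
- Silylate commercial methyl (R)-3-hydroxybutanoate (TBSCl, imidazole) to give methyl (3R)-3-[(tert-butyldimethylsilyl)oxy]butanoate F6.
- Acylate the dianion of methyl acetoacetate (NaH, then n-BuLi, THF, 0 °C) with F6 to give methyl (7R)-7-[(tert-butyldimethylsilyl)oxy]-3,5-dioxooctanoate F7.
- Cyclise with DBU in toluene at 80 °C to give 6-[(2R)-2-[(tert-butyldimethylsilyl)oxy]propyl]-4-hydroxy-2H-pyran-2-one F8.
- Run the cascade of step 6 with 10 to give 3-[(5R)-5-[(tert-butyldimethylsilyl)oxy]-3-oxohexanoyl]-7-hydroxy-5-[(2S)-2-hydroxypropyl]-6,8-dimethyl-2H-chromen-2-one F9.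
- Treat with 1 M HCl in THF/H2O at rt. This removes the silyl group and the freed δ-hydroxy-1,3-diketone cyclodehydrates to 19. No bond to the stereocentre is broken, so R is carried over.

Further compounds
F1 | step 3 | 1,3-bis(methoxymethoxy)-2,4-dimethylbenzene | Cc1ccc(OCOC)c(C)c1OCOC
F2 | step 3 | N,N-diethyl-2,4-bis(methoxymethoxy)-3,5-dimethylbenzamide | CCN(CC)C(=O)c1cc(C)c(OCOC)c(C)c1OCOC
F3 | step 3 | N,N-diethyl-2-[(2S)-2-hydroxypropyl]-4,6-bis(methoxymethoxy)-3,5-dimethylbenzamide | CCN(CC)C(=O)c1c(C[C@H](C)O)c(C)c(OCOC)c(C)c1OCOC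
F4 | step 3 | (3S)-6,8-dihydroxy-3,5,7-trimethyl-3,4-dihydro-1H-isochromen-1-one | C[C@H]1Cc2c(C)c(O)c(C)c(O)c2C(=O)O1
F5 | step 6 | methyl (6E)-3,5-dioxooct-6-enoate | C/C=C/C(=O)CC(=O)CC(=O)OC
F6 | step 7 | methyl (3R)-3-[(tert-butyldimethylsilyl)oxy]butanoate | C[C@@H](O[Si](C)(C)C(C)(C)C)CC(=O)OC
F7 | step 7 | methyl (7R)-7-[(tert-butyldimethylsilyl)oxy]-3,5-dioxooctanoate | C[C@@H](O[Si](C)(C)C(C)(C)C)CC(=O)CC(=O)CC(=O)OC
F8 | step 7 | 6-[(2R)-2-[(tert-butyldimethylsilyl)oxy]propyl]-4-hydroxy-2H-pyran-2-one | C[C@@H](O[Si](C)(C)C(C)(C)C)CC1=CC(O)=CC(=O)O1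
F9 | step 7 | 3-[(5R)-5-[(tert-butyldimethylsilyl)oxy]-3-oxohexanoyl]-7-hydroxy-5-[(2S)-2-hydroxypropyl]-6,8-dimethyl-2H-chromen-2-one | C[C@@H](O[Si](C)(C)C(C)(C)C)CC(=O)CC(=O)c1cc2c(C[C@H](C)O)c(C)c(O)c(C)c2oc1=O
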